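The 2,2‑dimethyl‑2H‑pyran is cut away from ring A (C1 quaternary, C2 enol carbon, C3 benzoyl‑bearing, C4 ketone, C4a, C8a) at its C4a–CH and O–C(CH3)2 bonds. The pyran is fused across C4a=C8a; C4a is the only hydrogen‑bearing carbon of the cyclohexanetrione and C8a carries oxygen, so Knoevenagel condensation of 3‑methylbut‑2‑enal at C4a and oxa‑6π electrocyclisation through the C8a oxygen build the ring in one final operation on the free acid. The precursor is the 2‑benzoyl‑4,4‑dialkylcyclohexane‑1,3,5‑trione acid: C1 comes from an enantioselective phase‑transfer prenylation of a mixed malonate, the side‑chain centre from (S)‑lavandulol, ring A from dianion acylation and Dieckmann closure.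

Key step: step 13

Remark on numbering: the side chain is counted C1'–C5' from ring A, C2' being the isopropenyl‑bearing methine. The target is (S) at C1 and (R) at C2'.

Assumption: the facial sense of the phase‑transfer prenylation (step 6) is taken to follow that of simple tert‑butyl α‑alkylmalonates, which points to the (R,R) antipode of the catalyst for the (S)‑configured centre of 10. A pilot run with each antipode (both commercial) settles the choice; nothing else in the route changes.

Remark: enolates formed by simple deprotonation of a numbered compound in the same flask (steps 4, 6, 11, 12) are treated as the reacting form of that compound. The separately prepared dianion of step 10 and all covalent intermediates are numbered.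

**Step 1**
Reactants: 1 racemic lavandulol
Product: 2 (S)‑lavandulol
Conditions: Candida antarctica lipase B (immobilised), vinyl acetate, hexane, 25 °C, run past half conversion; chromatography
Reagents that add atoms: none
Why: Lipase‑catalysed kinetic resolution by transesterification, in which the enzyme is expected to acylate the (R)‑alcohol faster, so the recovered alcohol should be the (S)‑enantiomer in high purity; this sets the C2' stereocentre.

**Step 2**
Reactants: 2 (S)‑lavandulol
Product: 3 (S)‑lavandulyl iodide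
Conditions: PPh3, I2, imidazole, CH2Cl2, 0 °C → rt
Reagents that add atoms: iodine, II
Why: Appel‑type iodination by SN2 displacement at the primary carbinol carbon, which leaves the adjacent stereocentre and both alkenes untouched.

**Step 3**
Reactants: 4 mono‑tert‑butyl malonate, 5 2,2‑diphenylethanol
Product: 6 tert‑butyl 2,2‑diphenylethyl malonate
Conditions: EDC·HCl, DMAP (0.1 equiv), CH2Cl2, 0 °C → rt
Reagents that add atoms: none
Why: Steglich (carbodiimide) esterification of a malonic half‑ester; the tert‑butyl/2,2‑diphenylethyl pair is an ester combination on which asymmetric phase‑transfer alkylation performs well, and it keeps one primary ester for the Dieckmann closure.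

**Step 4**
Reactants: 3 (S)‑lavandulyl iodide, 6 tert‑butyl 2,2‑diphenylethyl malonate
Product: 7 tert‑butyl 2,2‑diphenylethyl 2‑[(2R)‑5‑methyl‑2‑(prop‑1‑en‑2‑yl)hex‑4‑en‑1‑yl]malonate (both epimers at the malonate carbon)
Conditions: 6 (1.5 equiv), NaH (1.4 equiv), THF/DMF, 0 °C; then 3, 60 °C
Reagents that add atoms: none
Why: Malonic ester alkylation (SN2) with a β‑branched primary iodide, with excess malonate to suppress dialkylation; the epimeric malonate CH is erased in step 6.

**Step 5**
Reactants: 7 lavandulyl malonate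
Product: 8 tert‑butyl 2,2‑diphenylethyl 2‑[(2S)‑3‑(3,3‑dimethyloxiran‑2‑yl)‑2‑(prop‑1‑en‑2‑yl)propyl]malonate (epimers at the oxirane and malonate carbons)
Conditions: mCPBA (1.05 equiv), NaHCO3, CH2Cl2, −10 → 0 °C
Reagents that add atoms: mCPBA (3‑chloroperoxybenzoic acid), OOC(=O)c1cccc(Cl)c1
Why: Prilezhaev epoxidation, in which the trisubstituted alkene reacts much faster than the 1,1‑disubstituted isopropenyl group; the epoxide is a base‑stable masked aldehyde, so no Michael acceptor is present when the malonate enolate is formed in step 6.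

**Step 6**
Reactants: 8 epoxy malonate, 9 prenyl bromide
Product: 10 tert‑butyl 2,2‑diphenylethyl (2S)‑2‑[(2S)‑3‑(3,3‑dimethyloxiran‑2‑yl)‑2‑(prop‑1‑en‑2‑yl)propyl]‑2‑(3‑methylbut‑2‑en‑1‑yl)malonate (epimers at the oxirane carbon)
Conditions: 9 (5 equiv), 50% aq. KOH, (R,R)‑3,4,5‑trifluorophenyl‑NAS bromide (N‑spiro bis‑binaphthyl quaternary ammonium bromide, 5–10 mol%), toluene, −40 °C
Reagents that add atoms: none
Why: Enantioselective phase‑transfer alkylation of a tert‑butyl α‑alkylmalonate with a reactive allylic bromide, in which the chiral ammonium–enolate ion pair exposes one enolate face and so sets the quaternary centre that becomes C1; the minor epimer is a diastereomer (because of C2') and is removed at the stage of 11.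

**Step 7**
Reactants: 10 prenylated epoxy malonate
Product: 11 tert‑butyl 2,2‑diphenylethyl (2S)‑2‑(3‑methylbut‑2‑en‑1‑yl)‑2‑[(2S)‑4‑oxo‑2‑(prop‑1‑en‑2‑yl)butyl]malonate
Conditions: H5IO6 (1.5 equiv), THF/H2O, 0 °C → rt; chromatography
Reagents that add atoms: none
Why: Periodic acid hydrolysis and glycol cleavage of a trisubstituted epoxide to aldehyde plus acetone, under which isolated alkenes and the tert‑butyl ester survive; both oxirane epimers converge on one aldehyde.

**Step 8**
Reactants: 11 aldehyde, 12 methyl 2‑(triphenyl‑λ5‑phosphanylidene)propanoate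
Product: 13 1‑tert‑butyl 3‑(2,2‑diphenylethyl) (2S)‑2‑[(2R,4E)‑6‑methoxy‑5‑methyl‑6‑oxo‑2‑(prop‑1‑en‑2‑yl)hex‑4‑en‑1‑yl]‑2‑(3‑methylbut‑2‑en‑1‑yl)propanedioate
Conditions: 12 (1.5 equiv), CH2Cl2, 25–40 °C
Reagents that add atoms: none
Why: Wittig olefination with a stabilised α‑methyl ylide, which gives the (E)‑2‑methyl enoate (chain trans to the ester) and so installs the C4'=C5' alkene after the quaternary centre is in place.

**Step 9**
Reactants: 13 triester
Product: 15 (2R)‑2‑[(2,2‑diphenylethoxy)carbonyl]‑2‑[(2R,4E)‑6‑methoxy‑5‑methyl‑6‑oxo‑2‑(prop‑1‑en‑2‑yl)hex‑4‑en‑1‑yl]‑5‑methylhex‑4‑enoic acid, via trimethylsilyl ester 14 (not isolated)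
Conditions: Me3SiOTf (3 equiv), 2,6‑lutidine (4 equiv), CH2Cl2, 0 °C → rt; then cold aq. citric acid
Reagents that add atoms: none
Why: Silyl triflate‑mediated tert‑butyl ester cleavage (loss of isobutene from the O‑silylated ester) in a buffered aprotic medium, so that no protic acid can lactonise the prenyl or isopropenyl group onto the new acid; the methyl and primary alkyl esters cannot ionise and stay.

**Step 10**
Reactants: 15 half‑acid, 16 benzoylacetone
Product: 19 2,2‑diphenylethyl (2R)‑2‑[(2R,4E)‑6‑methoxy‑5‑methyl‑6‑oxo‑2‑(prop‑1‑en‑2‑yl)hex‑4‑en‑1‑yl]‑2‑(3‑methylbut‑2‑en‑1‑yl)‑3,5,7‑trioxo‑7‑phenylheptanoate, via acid chloride 17 (not isolated), via dilithio benzoylacetone 18 (not isolated)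
Conditions: 15, 1‑chloro‑N,N,2‑trimethylprop‑1‑en‑1‑amine (1.2 equiv), CH2Cl2, 0 °C → rt; added at −78 °C to 18 [16 (2.5 equiv), LiN(i‑Pr)2 (5 equiv), THF, −78 → 0 °C]; aq. NH4Cl at −78 °C
Reagents that add atoms: none
Why: Neutral acid chloride formation with an α‑chloroenamine (no HCl, and no ketene is possible at a quaternary carbon) followed by C‑acylation of a β‑diketone dianion at its terminal carbon, its most nucleophilic site, which gives the 1,3,5‑triketone.

**Step 11**
Reactants: 19 triketo ester
Product: 20 methyl (2E,5R)‑6‑[(1S)‑3‑benzoyl‑2‑hydroxy‑1‑(3‑methylbut‑2‑en‑1‑yl)‑4,6‑dioxocyclohex‑2‑en‑1‑yl]‑2‑methyl‑5‑(prop‑1‑en‑2‑yl)hex‑2‑enoate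
Conditions: NaH (2.1 equiv), THF, 0 → 50 °C; then cold 1 M HCl
Reagents that add atoms: none
Why: Dieckmann (intramolecular Claisen) condensation in which only attack of the benzoyl‑flanked carbon (the future C3) on the ester gives a six‑membered ring and deprotonation of the acidic cyclic trione drives the closure; C1 is quaternary and cannot epimerise, and which carboxyl became C8a and which C2 was fixed in steps 9 and 10.

**Step 12**
Reactants: 20 trione methyl ester
Product: 21 (2E,5R)‑6‑[(1S)‑3‑benzoyl‑2‑hydroxy‑1‑(3‑methylbut‑2‑en‑1‑yl)‑4,6‑dioxocyclohex‑2‑en‑1‑yl]‑2‑methyl‑5‑(prop‑1‑en‑2‑yl)hex‑2‑enoic acid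
Conditions: LiOH·H2O (8 equiv), THF/MeOH/H2O, 25 → 45 °C; then cold 1 M HCl
Reagents that add atoms: water, O
Why: Saponification of the conjugated methyl ester, during which the trione is present as its delocalised enolate, which shields the C2 and C8a carbonyls flanking C1 from retro‑Claisen attack.

**Step 13**
Reactants: 21 trione acid, 22 3‑methylbut‑2‑enal
Product: 24 CNP0333091.1 (2E,5R)‑6‑[(8S)‑6‑benzoyl‑7‑hydroxy‑2,2‑dimethyl‑8‑(3‑methylbut‑2‑en‑1‑yl)‑5‑oxo‑5,8‑dihydro‑2H‑chromen‑8‑yl]‑2‑methyl‑5‑(prop‑1‑en‑2‑yl)hex‑2‑enoic acid, via Knoevenagel oxatriene 23 (not isolated)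
Conditions: 22 (3 equiv), ethylenediammonium diacetate (0.2 equiv), MeOH, 25 → 50 °C
Reagents that add atoms: none
Why: The amine salt activates 22 as its iminium ion, the enolised trione adds through C4a (its only C–H carbon) and loss of the amine gives the 3‑methylbut‑2‑enylidene trione 23, a 1‑oxatriene (O=C8a–C4a=CH–CH=CMe2), which closes by thermal disrotatory oxa‑6π electrocyclisation to form the O–C(CH3)2 bond and with it the pyran. The closest known reaction type is the formal [3+3] annulation of cyclic 1,3‑diones, 1,3,5‑triones and acylphloroglucinols with α,β‑unsaturated aldehydes under amine‑salt catalysis. The one new ring is a 2H‑pyran closed in the 6π‑electrocyclic mode; no stereocentre is created (the new sp3 carbon carries two methyl groups), and C1 and C2' are not touched. The selectivity needed is regiochemical, closure through the C8a oxygen and not the C4 oxygen: the C4 oxygen is held in the hydrogen‑bonded 2‑benzoyl‑1,3‑dione chelate with C2–OH and the benzoyl carbonyl, and because the closure is reversible the mixture should drain to the isomer that keeps this chelate, which is the target. Excess 22 suppresses Michael capture of 23 by a second trione, and the buffered medium leaves the carboxylic acid, the alkenes and both stereocentres alone.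

**Compound list**
1 | racemic lavandulol, (±)‑5‑methyl‑2‑(prop‑1‑en‑2‑yl)hex‑4‑en‑1‑ol | C=C(C)C(CC=C(C)C)CO | starting material
2 | (S)‑lavandulol | C=C(C)[C@H](CC=C(C)C)CO | intermediate
3 | (S)‑lavandulyl iodide, (3S)‑3‑(iodomethyl)‑2,6‑dimethylhepta‑1,5‑diene | C=C(C)[C@H](CC=C(C)C)CI | intermediate
4 | mono‑tert‑butyl malonate, 3‑tert‑butoxy‑3‑oxopropanoic acid | CC(C)(C)OC(=O)CC(=O)O | starting material
5 | 2,2‑diphenylethanol | OCC(c1ccccc1)c1ccccc1 | starting material
6 | tert‑butyl 2,2‑diphenylethyl malonate | CC(C)(C)OC(=O)CC(=O)OCC(c1ccccc1)c1ccccc1 | intermediate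
7 | tert‑butyl 2,2‑diphenylethyl 2‑[(2R)‑lavandulyl]malonate, malonate carbon unassigned | C=C(C)[C@H](CC=C(C)C)CC(C(=O)OCC(c1ccccc1)c1ccccc1)C(=O)OC(C)(C)C | intermediate
8 | monoepoxide of 7 at the trisubstituted alkene, oxirane and malonate carbons unassigned | C=C(C)[C@H](CC1OC1(C)C)CC(C(=O)OCC(c1ccccc1)c1ccccc1)C(=O)OC(C)(C)C | intermediate
9 | prenyl bromide, 1‑bromo‑3‑methylbut‑2‑ene | CC(C)=CCBr | starting material
10 | (S)‑configured quaternary prenyl epoxy malonate, oxirane carbon unassigned | C=C(C)[C@H](CC1OC1(C)C)C[C@@](CC=C(C)C)(C(=O)OCC(c1ccccc1)c1ccccc1)C(=O)OC(C)(C)C | intermediate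
11 | quaternary malonate aldehyde, (S) at the malonate carbon, (S) at C2' | C=C(C)[C@H](CC=O)C[C@@](CC=C(C)C)(C(=O)OCC(c1ccccc1)c1ccccc1)C(=O)OC(C)(C)C | intermediate
12 | methyl 2‑(triphenyl‑λ5‑phosphanylidene)propanoate | COC(=O)C(C)=P(c1ccccc1)(c1ccccc1)c1ccccc1 | starting material
13 | triester with (E)‑2‑methyl enoate side chain, (S) at the malonate carbon, (R) at C2' | C=C(C)[C@H](C/C=C(\C)C(=O)OC)C[C@@](CC=C(C)C)(C(=O)OCC(c1ccccc1)c1ccccc1)C(=O)OC(C)(C)C | intermediate
14 | trimethylsilyl ester of 15 | C=C(C)[C@H](C/C=C(\C)C(=O)OC)C[C@@](CC=C(C)C)(C(=O)OCC(c1ccccc1)c1ccccc1)C(=O)O[Si](C)(C)C | intermediate (not isolated)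
15 | quaternary malonic half‑acid, 2,2‑diphenylethyl ester retained, (R) at the quaternary carbon | C=C(C)[C@H](C/C=C(\C)C(=O)OC)C[C@@](CC=C(C)C)(C(=O)OCC(c1ccccc1)c1ccccc1)C(=O)O | intermediate
16 | benzoylacetone, 1‑phenylbutane‑1,3‑dione | CC(=O)CC(=O)c1ccccc1 | starting material
17 | acid chloride of 15 | C=C(C)[C@H](C/C=C(\C)C(=O)OC)C[C@@](CC=C(C)C)(C(=O)OCC(c1ccccc1)c1ccccc1)C(=O)Cl | intermediate (not isolated)
18 | dilithio dianion of benzoylacetone | C=C(O[Li])C=C(O[Li])c1ccccc1 | intermediate (not isolated)
19 | 3,5,7‑trioxo‑7‑phenylheptanoate with quaternary C2, (R) | C=C(C)[C@H](C/C=C(\C)C(=O)OC)C[C@@](CC=C(C)C)(C(=O)OCC(c1ccccc1)c1ccccc1)C(=O)CC(=O)CC(=O)c1ccccc1 | intermediate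
20 | 2‑benzoyl‑4,4‑dialkylcyclohexane‑1,3,5‑trione, side‑chain methyl ester, (S) at C1, (R) at C2' | C=C(C)[C@H](C/C=C(\C)C(=O)OC)C[C@@]1(CC=C(C)C)C(O)=C(C(=O)c2ccccc2)C(=O)CC1=O | intermediate
21 | trione acid with free C4a–H, precursor of the key step | C=C(C)[C@H](C/C=C(\C)C(=O)O)C[C@@]1(CC=C(C)C)C(O)=C(C(=O)c2ccccc2)C(=O)CC1=O | intermediate
22 | 3‑methylbut‑2‑enal | CC(C)=CC=O | starting material
23 | C4a‑(3‑methylbut‑2‑enylidene) trione acid, the 1‑oxatriene | C=C(C)[C@H](C/C=C(\C)C(=O)O)C[C@@]1(CC=C(C)C)C(O)=C(C(=O)c2ccccc2)C(=O)C(=CC=C(C)C)C1=O | intermediate (not isolated)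
24 | CNP0333091.1 | C=C(C)[C@H](C/C=C(\C)C(=O)O)C[C@@]1(CC=C(C)C)C(O)=C(C(=O)c2ccccc2)C(=O)C2=C1OC(C)(C)C=C2 | target

**Total step count:** 13
**Longest linear sequence:** 12 steps (1 → 2 → 3 → 7 → 8 → 10 → 11 → 13 → 15 → 19 → 20 → 21 → 24; step 3 is a one‑step side branch).

**Steps most likely to fail**

Step 6, phase‑transfer prenylation. The ion pair may discriminate the enolate faces poorly because the α‑substituent is a large branched chain, or the hindered enolate may alkylate sluggishly at low temperature. The fallback sets out from 8 and gives up catalyst control: ordinary malonate alkylation with 9 (NaH, THF/DMF, 0 °C → rt) should give the C1‑epimeric prenylated epoxy malonate F1. Cleavage with H5IO6 as in step 7 then gives the C1‑epimeric aldehyde F2, which is only two diastereomers once the oxirane carbon is gone. Preparative HPLC separates them, and the epimer with the (S) quaternary carbon is 11, where the route is rejoined.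

Step 10, acylation of the dianion. The strongly basic dianion may O‑acylate, acylate twice, or attack the other ester groups instead of coupling cleanly at its terminal carbon with the hindered acid chloride. The fallback sets out from 15 and 16 and replaces the dianion with a neutral nucleophile. Compound 16 is silylated (Me3SiCl, Et3N) to the mono silyl enol ether (Z)‑4‑phenyl‑4‑(trimethylsilyloxy)but‑3‑en‑2‑one F3, then (LiN(i‑Pr)2, Me3SiCl, THF, −78 °C) to the bis(silyl enol ether) 1‑phenyl‑1,3‑bis(trimethylsilyloxy)buta‑1,3‑diene F4. The acid chloride 17 is made from 15 as before and combined with F4 in CH2Cl2 (−78 °C → rt, optional catalytic Me3SiOTf), a Mukaiyama‑type C‑acylation at the terminal diene carbon without strong base. Aqueous work‑up delivers 19, where the route is rejoined.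

Step 13, key annulation. The oxatriene may close through the C4 oxygen to the regioisomeric pyran, or be intercepted by a second trione as a Michael bis‑adduct, and regioisomeric free acids may be hard to separate. The fallback sets out from the methyl ester 20 and moves the annulation one stage earlier. Condensation with 22 under Ca(OH)2 in MeOH, where the calcium chelate of the 2‑benzoyl‑1,3‑dione unit holds the C4 oxygen, should give the pyran methyl ester of the target F5. As a neutral ester it is separated from its regioisomer on silica, and the unwanted isomer is re‑equilibrated by heating, the oxa‑6π closure being reversible. Saponification of F5 with LiOH (THF/H2O, rt) then reaches 24.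

**Further compounds**
F1 | step 6 | C1‑epimeric prenylated epoxy malonate | C=C(C)[C@H](CC1OC1(C)C)CC(CC=C(C)C)(C(=O)OCC(c1ccccc1)c1ccccc1)C(=O)OC(C)(C)C
F2 | step 6 | C1‑epimeric aldehyde | C=C(C)[C@H](CC=O)CC(CC=C(C)C)(C(=O)OCC(c1ccccc1)c1ccccc1)C(=O)OC(C)(C)C
F3 | step 10 | (Z)‑4‑phenyl‑4‑(trimethylsilyloxy)but‑3‑en‑2‑one | CC(=O)/C=C(\O[Si](C)(C)C)c1ccccc1
F4 | step 10 | (Z)‑1‑phenyl‑1,3‑bis(trimethylsilyloxy)buta‑1,3‑diene | C=C(O[Si](C)(C)C)/C=C(\O[Si](C)(C)C)c1ccccc1
F5 | step 13 | pyran methyl ester of the target | C=C(C)[C@H](C/C=C(\C)C(=O)OC)C[C@@]1(CC=C(C)C)C(O)=C(C(=O)c2ccccc2)C(=O)C2=C1OC(C)(C)C=C2
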